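**Plan**
- Cuts (halimane numbering: ring A = C1–C5 and C10, ring B = C5–C10, C17 on C8, C20 on C9, C18/C19 on C4, side chain C11–C16). The cuts are C12–C13 to a purchased butenolide, the C19–O acyl bond, C2–C3 and C4–C5 of ring A in one [4+2] retron, C10–C1 (vinyl), then C9–C11 and C8–C17 back to (S)-carvone.
- Enabling feature: ring A holds quaternary C4 (C18 methyl, C19 CH2O) beside the C3 ketone and is fused through C5=C10. After an alkene shift this is the adduct of the ring B diene C5=C10–C1=C2 with the α,β-bond of a 2-methylallenoate, which supplies C3, C4, C18 and C19; its =CH2 masks the ketone.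
- Forward order: ring B is the carvone ring and ring A closes in the Diels–Alder step. The alkene is then moved to C5=C10 through a C6 ketone, C19 is acylated, C3 is unmasked, and the butenolide is joined last by Negishi coupling.
- Stereochemistry: the carvone stereocentre directs C8 (anti cuprate addition) and C9 (anti alkylation) and becomes C6–O by Criegee rearrangement. C6 is then inverted (oxidation, Luche reduction) so that its silyl ether and C20 shield the same diene face. C4 follows from addition to the open face with the ester exo, C5 is erased, and C6 is finally set by CBS reduction.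

Key step: step 9

Assumption: with this hindered semicyclic diene the allenoate ester is taken to prefer the exo position for steric reasons. The opposite preference is covered by the first fallback, which uses the C6 epimer of the diene that the route passes through anyway.

Step 1
Reactants: 1 (S)-carvone; 2 methyl bromoacetate
Product: 4 methyl 2-[(1R,2S,4S)-1,2-dimethyl-6-oxo-4-(prop-1-en-2-yl)cyclohexyl]acetate, via lithium enolate 3 (not isolated)
Conditions: MeLi, CuI, Et2O, 0 °C; add 1, −78 to 0 °C; then 2, DMPU, THF, −78 °C to rt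
Reagents that add atoms: lithium dimethylcuprate (from MeLi and CuI), [Li+].C[Cu-]C
Why: Gilman conjugate addition with enolate trapping: the cuprate adds anti to the C6 isopropenyl group (sets C8), and the regiodefined enolate is alkylated by the reactive α-bromo ester along the axial path anti to the new axial C8 methyl group (sets quaternary C9 with C11 trans to C17).

Step 2
Reactants: 4 keto ester
Product: 6 methyl 2-[(1R,4S,6S)-1,6-dimethyl-4-(prop-1-en-2-yl)-2-{[(trifluoromethyl)sulfonyl]oxy}cyclohex-2-en-1-yl]acetate, via potassium enolate 5 (not isolated)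
Conditions: KN(SiMe3)2, THF, −78 °C; then PhNTf2, −78 to 0 °C
Reagents that add atoms: N-phenylbis(trifluoromethanesulfonimide), FC(F)(F)S(=O)(=O)N(c1ccccc1)S(=O)(=O)C(F)(F)F; potassium bis(trimethylsilyl)amide, [K+].C[Si](C)(C)[N-][Si](C)(C)C (potassium only in 5)
Why: Kinetic enolate O-sulfonylation (enol triflate synthesis): C9 is quaternary so only C5 can be deprotonated, the ketone is far more acidic than the ester, and because C6 still carries carbon and not oxygen the enolate has no β-leaving group to expel.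

Step 3
Reactants: 6 enol triflate
Product: 9 methyl 2-[(1R,4S,6S)-4-acetoxy-1,6-dimethyl-2-{[(trifluoromethyl)sulfonyl]oxy}cyclohex-2-en-1-yl]acetate, via methoxy hydroperoxide 7 (not isolated), via peroxyacetate 8 (not isolated)
Conditions: O3, CH2Cl2/MeOH, −78 °C, Sudan Red 7B end point; evaporate; then Ac2O, Et3N, DMAP (cat.), CH2Cl2, 0 °C to reflux
Reagents that add atoms: ozone, [O-][O+]=O; methanol, CO; acetic anhydride, CC(=O)OC(C)=O (acetyl only in 8)
Why: Ozonolysis in methanol followed by Criegee rearrangement of the derived peroxyacetate: ozone takes the electron-rich 1,1-disubstituted alkene in preference to the electron-poor enol triflate, and C6 migrates from carbon to oxygen with retention, so the carvone stereocentre becomes the 6S acetate.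

Step 4
Reactants: 9 allylic acetate
Product: 10 methyl 2-[(1R,4S,6S)-4-hydroxy-1,6-dimethyl-2-{[(trifluoromethyl)sulfonyl]oxy}cyclohex-2-en-1-yl]acetate
Conditions: K2CO3 (cat.), MeOH, 0 °C
Reagents that add atoms: none
Why: Base-catalysed transesterification (Zemplén-type methanolysis): with C10 held as the enol triflate there is no acidic C5 hydrogen and hence no E1cB loss of acetate, and the C12 methyl ester only exchanges with itself in methanol.

Step 5
Reactants: 10 hydroxy triflate
Product: 11 methyl 2-[(1R,4S,6S)-2-ethenyl-4-hydroxy-1,6-dimethylcyclohex-2-en-1-yl]acetate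
Conditions: Bu3SnCH=CH2, Pd(PPh3)4 (cat.), LiCl, THF, 65 °C
Reagents that add atoms: tributyl(vinyl)stannane, C=C[Sn](CCCC)(CCCC)CCCC
Why: Stille coupling of a cyclohexenyl triflate with a vinylstannane in the presence of LiCl, the standard entry to 1-vinylcyclohexenes, which tolerates the free alcohol and the ester and forms C10–C1.

Step 6
Reactants: 11 (6S)-dienol
Product: 12 methyl 2-[(1R,6S)-2-ethenyl-1,6-dimethyl-4-oxocyclohex-2-en-1-yl]acetate
Conditions: MnO2, CH2Cl2, rt
Reagents that add atoms: none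
Why: Allylic alcohol oxidation with MnO2, selective for the dienylic C6 carbinol and neutral enough for the diene and the ester.

Step 7
Reactants: 12 dienone
Product: 13 methyl 2-[(1R,4R,6S)-2-ethenyl-4-hydroxy-1,6-dimethylcyclohex-2-en-1-yl]acetate
Conditions: NaBH4, CeCl3·7H2O, MeOH, −78 °C
Reagents that add atoms: none
Why: Luche 1,2-reduction: hydride reaches the C6 carbonyl from the face anti to the C8 methyl group, as in the reduction of carvone to cis-carveol, and gives the 6R alcohol cis to C17.

Step 8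
Reactants: 13 (6R)-dienol
Product: 14 methyl 2-[(1R,4R,6S)-4-[(tert-butyldimethylsilyl)oxy]-2-ethenyl-1,6-dimethylcyclohex-2-en-1-yl]acetate
Conditions: TBSCl, imidazole, DMF, rt
Reagents that add atoms: tert-butyldimethylsilyl chloride, CC(C)(C)[Si](C)(C)Cl
Why: Standard silylation of an unhindered secondary allylic alcohol, which installs the bulky group that will shield one face of the diene.

Step 9
Reactants: 14 ring B diene; 15 ethyl 2-methylbuta-2,3-dienoate
Product: 16 ethyl (1R,5R,6S,8R,8aS)-8-[(tert-butyldimethylsilyl)oxy]-5-(2-methoxy-2-oxoethyl)-1,5,6-trimethyl-2-methylidene-1,2,3,5,6,7,8,8a-octahydronaphthalene-1-carboxylate (halimane descriptors 4R,5S,6R,8S,9R)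
Conditions: 15 (5 equiv), BHT (cat.), toluene, sealed tube, 120 °C
Reagents that add atoms: none
Why: Thermal, concerted but asynchronous [4+2] cycloaddition in which the electrophilic central allene carbon (C3) bonds ahead to the unhindered diene terminus C2 and the ester-bearing α-carbon (C4) then closes onto C5. The closest known reaction type is the Diels–Alder reaction of 1-vinylcyclohexenes with 2-alkylallenoates or methacrylate-type dienophiles, an established way to build a quaternary carbon next to a ring-fusion carbon. Ring A closes as a six-membered carbocycle by suprafacial addition of the conjugated α,β-bond of the allene across the s-cis diene C5=C10–C1=C2, which leaves the distal allene bond as the C3 methylene and moves the ring alkene to C1=C10. C5 is set by the diene face: the cis C6/C8 pair locks ring B in the half-chair with C17 and the silyloxy group pseudoequatorial and C20 pseudoaxial, so C20 and the silyl ether shield one face together and the dienophile adds to the other, the face that carries C11. C4 is set by that face together with the exo placement of the ester: the room under ring B is narrowed by C11 and the axial hydrogens on C6 and C8, so the compact methyl group goes there and the long, flat ester points away, which puts C19 on the face of C20 and C18 on the face of C11 as in the target. The step thus needs regio-, facial and exo selectivity, secured by the polarity and steric match of C2 with C3, by the two shielding groups on one face of 14 and by working without a Lewis acid, which would draw the ester under the diene; C5 is erased later, so only the pairing of face and ester orientation counts.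

Step 10
Reactants: 16 cycloadduct
Product: 17 ethyl (1R,5R,6S,8R,8aS)-8-hydroxy-5-(2-methoxy-2-oxoethyl)-1,5,6-trimethyl-2-methylidene-1,2,3,5,6,7,8,8a-octahydronaphthalene-1-carboxylate
Conditions: HF·pyridine, THF, 0 °C to rt
Reagents that add atoms: none
Why: Fluoride-mediated silyl ether cleavage under mildly acidic conditions, chosen so that no free C6 alkoxide is formed that could attack the C19 ester.

Step 11
Reactants: 17 alcohol
Product: 19 ethyl (1S,5R,6S)-5-(2-methoxy-2-oxoethyl)-1,5,6-trimethyl-2-methylidene-8-oxo-1,2,3,4,5,6,7,8-octahydronaphthalene-1-carboxylate, via β,γ-unsaturated ketone 18 (not isolated)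
Conditions: Dess–Martin periodinane, CH2Cl2, rt; aqueous Na2S2O3/NaHCO3 wash; then DBU (cat.), CH2Cl2, rt
Reagents that add atoms: none
Why: Dess–Martin oxidation followed by base-catalysed conjugation of a β,γ-unsaturated ketone: DBU removes the doubly activated C5 hydrogen and the dienolate is reprotonated at C1, which gives the tetrasubstituted C5=C10 enone and erases C5, while quaternary C4 cannot epimerise.

Step 12
Reactants: 19 enone
Product: 20 ethyl (1S,5R,6S,8S)-8-hydroxy-5-(2-methoxy-2-oxoethyl)-1,5,6-trimethyl-2-methylidene-1,2,3,4,5,6,7,8-octahydronaphthalene-1-carboxylate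
Conditions: (R)-2-methyl-CBS-oxazaborolidine, catecholborane, toluene, −78 °C
Reagents that add atoms: none
Why: Corey–Bakshi–Shibata reduction: the (R)-oxazaborolidine tells the fully substituted alkenyl flank (C5) from the C7 methylene and delivers hydride to the Re face of the C6 ketone to give the 6S alcohol, and catecholborane at low temperature touches neither the esters nor the C3 methylene.

Step 13
Reactants: 20 allylic alcohol
Product: 21 ethyl (1S,5R,6S,8S)-5-(2-methoxy-2-oxoethyl)-1,5,6-trimethyl-2-methylidene-8-[(triethylsilyl)oxy]-1,2,3,4,5,6,7,8-octahydronaphthalene-1-carboxylate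
Conditions: TESOTf, 2,6-lutidine, CH2Cl2, −78 to 0 °C
Reagents that add atoms: triethylsilyl trifluoromethanesulfonate, CC[Si](CC)(CC)OS(=O)(=O)C(F)(F)F
Why: Silyl triflate silylation of a hindered allylic alcohol, with a triethylsilyl group that is small enough to go on and to come off again under mild conditions at this crowded position.

Step 14
Reactants: 21 diester
Product: 22 2-[(1R,2S,4S,5S)-5-(hydroxymethyl)-1,2,5-trimethyl-6-methylidene-4-[(triethylsilyl)oxy]-1,2,3,4,5,6,7,8-octahydronaphthalen-1-yl]ethan-1-ol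
Conditions: LiAlH4, THF, 0 °C to rt
Reagents that add atoms: none
Why: LiAlH4 reduction of both esters to primary alcohols, with the silyl ether and the unactivated alkenes inert.

Step 15
Reactants: 22 diol
Product: 23 [(1S,5R,6S,8S)-5-(2-iodoethyl)-1,5,6-trimethyl-2-methylidene-8-[(triethylsilyl)oxy]-1,2,3,4,5,6,7,8-octahydronaphthalen-1-yl]methanol
Conditions: PPh3, I2, imidazole (1.05 equiv each, premixed), CH2Cl2, 0 °C
Reagents that add atoms: iodine, II
Why: Appel iodination under stoichiometric control: SN2 displacement is fast at the unbranched C12 carbinol and very slow at the neopentyl C19 carbinol, so only C12 is converted.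

Step 16
Reactants: 24 3-(4-hydroxyphenyl)propanoic acid
Product: 26 3-{4-[(tert-butyldimethylsilyl)oxy]phenyl}propanoic acid, via bis-silyl derivative 25 (not isolated)
Conditions: TBSCl (2.2 equiv), imidazole, DMF, rt; then AcOH/THF/H2O, rt
Reagents that add atoms: tert-butyldimethylsilyl chloride, CC(C)(C)[Si](C)(C)Cl
Why: Exhaustive silylation followed by selective hydrolysis of the far more labile silyl ester, a standard way to mask the phenol of a hydroxy acid.

Step 17
Reactants: 23 iodo alcohol; 26 silyl-protected acid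
Product: 27 [(1S,5R,6S,8S)-5-(2-iodoethyl)-1,5,6-trimethyl-2-methylidene-8-[(triethylsilyl)oxy]-1,2,3,4,5,6,7,8-octahydronaphthalen-1-yl]methyl 3-{4-[(tert-butyldimethylsilyl)oxy]phenyl}propanoate
Conditions: DCC, DMAP (cat.), CH2Cl2, rt
Reagents that add atoms: none
Why: Steglich esterification, which acylates the single free, neopentyl C19 alcohol under neutral conditions that leave the primary iodide and the silyl ethers alone.

Step 18
Reactants: 27 ester
Product: 29 [(1S,5R,6S,8S)-5-(2-iodoethyl)-1,5,6-trimethyl-2-oxo-8-[(triethylsilyl)oxy]-1,2,3,4,5,6,7,8-octahydronaphthalen-1-yl]methyl 3-{4-[(tert-butyldimethylsilyl)oxy]phenyl}propanoate, via vicinal diol 28 (not isolated)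
Conditions: OsO4 (cat.), NaIO4, 2,6-lutidine, dioxane/H2O, rt
Reagents that add atoms: osmium tetroxide, O=[Os](=O)(=O)=O; sodium periodate, [Na+].[O-]I(=O)(=O)=O (reoxidant, source of the oxygen turned over)
Why: Lemieux–Johnson cleavage: OsO4 dihydroxylates the accessible 1,1-disubstituted C3 methylene and not the shielded tetrasubstituted C5=C10 alkene, and periodate cleaves the diol to the C3 ketone, which cannot enolise toward quaternary C4.

Step 19
Reactants: 29 iodo ketone; 30 4-bromofuran-2(5H)-one
Product: 32 [(1S,5R,6S,8S)-1,5,6-trimethyl-2-oxo-5-[2-(5-oxo-2,5-dihydrofuran-3-yl)ethyl]-8-[(triethylsilyl)oxy]-1,2,3,4,5,6,7,8-octahydronaphthalen-1-yl]methyl 3-{4-[(tert-butyldimethylsilyl)oxy]phenyl}propanoate, via alkylzinc iodide 31 (not isolated)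
Conditions: activated Zn dust, LiCl, THF, 40 °C; then 30, Pd(OAc)2 (cat.), SPhos (cat.), THF, rt
Reagents that add atoms: zinc, [Zn] (only in 31)
Why: Negishi coupling: LiCl-assisted zinc insertion into the primary iodide tolerates ketone, ester and silyl ethers, and the alkylzinc iodide couples with the β-bromo butenolide under palladium catalysis with a bulky biaryl phosphine that outruns β-hydride elimination, forming C12–C13.

Step 20
Reactants: 32 bis-silyl ether
Product: 33 [(1S,5R,6S,8S)-8-hydroxy-1,5,6-trimethyl-2-oxo-5-[2-(5-oxo-2,5-dihydrofuran-3-yl)ethyl]-1,2,3,4,5,6,7,8-octahydronaphthalen-1-yl]methyl 3-(4-hydroxyphenyl)propanoate (CNP0301014.1; halimane descriptors 4S,6S,8S,9R)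
Conditions: HF·pyridine, pyridine, THF, 0 °C to rt
Reagents that add atoms: none
Why: Global fluoride desilylation with buffered HF·pyridine, which frees the C6 alcohol and the phenol without base, so that the β-acyloxy ketone, the ester and the butenolide stay intact.

**Compound list**
1 | (S)-carvone | CC1=CC[C@@H](CC1=O)C(C)=C | starting material
2 | methyl bromoacetate | COC(=O)CBr | starting material
3 | lithium (3S,5S)-2,3-dimethyl-5-(prop-1-en-2-yl)cyclohex-1-en-1-olate | C[C@H]1C[C@H](C(C)=C)CC([O-])=C1C.[Li+] | intermediate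
4 | methyl 2-[(1R,2S,4S)-1,2-dimethyl-6-oxo-4-(prop-1-en-2-yl)cyclohexyl]acetate | C[C@H]1C[C@H](C(C)=C)CC(=O)[C@]1(C)CC(=O)OC | intermediate
5 | potassium (3S,5S,6R)-6-(2-methoxy-2-oxoethyl)-5,6-dimethyl-3-(prop-1-en-2-yl)cyclohex-1-en-1-olate | C[C@H]1C[C@H](C(C)=C)C=C([O-])[C@]1(C)CC(=O)OC.[K+] | intermediate
6 | methyl 2-[(1R,4S,6S)-1,6-dimethyl-4-(prop-1-en-2-yl)-2-{[(trifluoromethyl)sulfonyl]oxy}cyclohex-2-en-1-yl]acetate | C[C@H]1C[C@H](C(C)=C)C=C(OS(=O)(=O)C(F)(F)F)[C@]1(C)CC(=O)OC | intermediate
7 | methyl 2-[(1R,4S,6S)-4-(1-hydroperoxy-1-methoxyethyl)-1,6-dimethyl-2-{[(trifluoromethyl)sulfonyl]oxy}cyclohex-2-en-1-yl]acetate (peroxy carbon configuration open) | C[C@H]1C[C@H](C(C)(OC)OO)C=C(OS(=O)(=O)C(F)(F)F)[C@]1(C)CC(=O)OC | intermediate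
8 | methyl 2-[(1R,4S,6S)-4-[1-(acetylperoxy)-1-methoxyethyl]-1,6-dimethyl-2-{[(trifluoromethyl)sulfonyl]oxy}cyclohex-2-en-1-yl]acetate | C[C@H]1C[C@H](C(C)(OC)OOC(C)=O)C=C(OS(=O)(=O)C(F)(F)F)[C@]1(C)CC(=O)OC | intermediate
9 | methyl 2-[(1R,4S,6S)-4-acetoxy-1,6-dimethyl-2-{[(trifluoromethyl)sulfonyl]oxy}cyclohex-2-en-1-yl]acetate | C[C@H]1C[C@H](OC(C)=O)C=C(OS(=O)(=O)C(F)(F)F)[C@]1(C)CC(=O)OC | intermediate
10 | methyl 2-[(1R,4S,6S)-4-hydroxy-1,6-dimethyl-2-{[(trifluoromethyl)sulfonyl]oxy}cyclohex-2-en-1-yl]acetate | C[C@H]1C[C@H](O)C=C(OS(=O)(=O)C(F)(F)F)[C@]1(C)CC(=O)OC | intermediate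
11 | methyl 2-[(1R,4S,6S)-2-ethenyl-4-hydroxy-1,6-dimethylcyclohex-2-en-1-yl]acetate | C[C@H]1C[C@H](O)C=C(C=C)[C@]1(C)CC(=O)OC | intermediate
12 | methyl 2-[(1R,6S)-2-ethenyl-1,6-dimethyl-4-oxocyclohex-2-en-1-yl]acetate | C[C@H]1CC(=O)C=C(C=C)[C@]1(C)CC(=O)OC | intermediate
13 | methyl 2-[(1R,4R,6S)-2-ethenyl-4-hydroxy-1,6-dimethylcyclohex-2-en-1-yl]acetate | C[C@H]1C[C@@H](O)C=C(C=C)[C@]1(C)CC(=O)OC | intermediate
14 | methyl 2-[(1R,4R,6S)-4-[(tert-butyldimethylsilyl)oxy]-2-ethenyl-1,6-dimethylcyclohex-2-en-1-yl]acetate | C[C@H]1C[C@@H](O[Si](C)(C)C(C)(C)C)C=C(C=C)[C@]1(C)CC(=O)OC | intermediate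
15 | ethyl 2-methylbuta-2,3-dienoate | C=C=C(C)C(=O)OCC | starting material
16 | ethyl (1R,5R,6S,8R,8aS)-8-[(tert-butyldimethylsilyl)oxy]-5-(2-methoxy-2-oxoethyl)-1,5,6-trimethyl-2-methylidene-1,2,3,5,6,7,8,8a-octahydronaphthalene-1-carboxylate | C[C@H]1C[C@@H](O[Si](C)(C)C(C)(C)C)[C@H]2C(=CCC(=C)[C@]2(C)C(=O)OCC)[C@]1(C)CC(=O)OC | intermediate
17 | ethyl (1R,5R,6S,8R,8aS)-8-hydroxy-5-(2-methoxy-2-oxoethyl)-1,5,6-trimethyl-2-methylidene-1,2,3,5,6,7,8,8a-octahydronaphthalene-1-carboxylate | C[C@H]1C[C@@H](O)[C@H]2C(=CCC(=C)[C@]2(C)C(=O)OCC)[C@]1(C)CC(=O)OC | intermediate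
18 | ethyl (1R,5R,6S,8aS)-5-(2-methoxy-2-oxoethyl)-1,5,6-trimethyl-2-methylidene-8-oxo-1,2,3,5,6,7,8,8a-octahydronaphthalene-1-carboxylate | C[C@H]1CC(=O)[C@H]2C(=CCC(=C)[C@]2(C)C(=O)OCC)[C@]1(C)CC(=O)OC | intermediate
19 | ethyl (1S,5R,6S)-5-(2-methoxy-2-oxoethyl)-1,5,6-trimethyl-2-methylidene-8-oxo-1,2,3,4,5,6,7,8-octahydronaphthalene-1-carboxylate | C[C@H]1CC(=O)C2=C(CCC(=C)[C@]2(C)C(=O)OCC)[C@]1(C)CC(=O)OC | intermediate
20 | ethyl (1S,5R,6S,8S)-8-hydroxy-5-(2-methoxy-2-oxoethyl)-1,5,6-trimethyl-2-methylidene-1,2,3,4,5,6,7,8-octahydronaphthalene-1-carboxylate | C[C@H]1C[C@H](O)C2=C(CCC(=C)[C@]2(C)C(=O)OCC)[C@]1(C)CC(=O)OC | intermediate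
21 | ethyl (1S,5R,6S,8S)-5-(2-methoxy-2-oxoethyl)-1,5,6-trimethyl-2-methylidene-8-[(triethylsilyl)oxy]-1,2,3,4,5,6,7,8-octahydronaphthalene-1-carboxylate | C[C@H]1C[C@H](O[Si](CC)(CC)CC)C2=C(CCC(=C)[C@]2(C)C(=O)OCC)[C@]1(C)CC(=O)OC | intermediate
22 | 2-[(1R,2S,4S,5S)-5-(hydroxymethyl)-1,2,5-trimethyl-6-methylidene-4-[(triethylsilyl)oxy]-1,2,3,4,5,6,7,8-octahydronaphthalen-1-yl]ethan-1-ol | C[C@H]1C[C@H](O[Si](CC)(CC)CC)C2=C(CCC(=C)[C@]2(C)CO)[C@]1(C)CCO | intermediate
23 | [(1S,5R,6S,8S)-5-(2-iodoethyl)-1,5,6-trimethyl-2-methylidene-8-[(triethylsilyl)oxy]-1,2,3,4,5,6,7,8-octahydronaphthalen-1-yl]methanol | C[C@H]1C[C@H](O[Si](CC)(CC)CC)C2=C(CCC(=C)[C@]2(C)CO)[C@]1(C)CCI | intermediate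
24 | 3-(4-hydroxyphenyl)propanoic acid | OC(=O)CCc1ccc(O)cc1 | starting material
25 | tert-butyldimethylsilyl 3-{4-[(tert-butyldimethylsilyl)oxy]phenyl}propanoate | CC(C)(C)[Si](C)(C)OC(=O)CCc1ccc(O[Si](C)(C)C(C)(C)C)cc1 | intermediate
26 | 3-{4-[(tert-butyldimethylsilyl)oxy]phenyl}propanoic acid | OC(=O)CCc1ccc(O[Si](C)(C)C(C)(C)C)cc1 | intermediate
27 | C19 ester of 23 with 26 (C3 methylene, C12 iodide, C6 triethylsilyl ether; 4S,6S,8S,9R) | C[C@H]1C[C@H](O[Si](CC)(CC)CC)C2=C(CCC(=C)[C@]2(C)COC(=O)CCc2ccc(O[Si](C)(C)C(C)(C)C)cc2)[C@]1(C)CCI | intermediate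
28 | C3 hydroxy, C3 hydroxymethyl diol from 27 (C3 configuration open, lost on cleavage) | C[C@H]1C[C@H](O[Si](CC)(CC)CC)C2=C(CCC(O)(CO)[C@]2(C)COC(=O)CCc2ccc(O[Si](C)(C)C(C)(C)C)cc2)[C@]1(C)CCI | intermediate
29 | C3 ketone, C12 iodide (4S,6S,8S,9R) | C[C@H]1C[C@H](O[Si](CC)(CC)CC)C2=C(CCC(=O)[C@]2(C)COC(=O)CCc2ccc(O[Si](C)(C)C(C)(C)C)cc2)[C@]1(C)CCI | intermediate
30 | 4-bromofuran-2(5H)-one | O=C1C=C(Br)CO1 | starting material
31 | C12 alkylzinc iodide from 29 | C[C@H]1C[C@H](O[Si](CC)(CC)CC)C2=C(CCC(=O)[C@]2(C)COC(=O)CCc2ccc(O[Si](C)(C)C(C)(C)C)cc2)[C@]1(C)CC[Zn]I | intermediate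
32 | bis-silyl ether of the target (C6 triethylsilyl, phenol tert-butyldimethylsilyl) | C[C@H]1C[C@H](O[Si](CC)(CC)CC)C2=C(CCC(=O)[C@]2(C)COC(=O)CCc2ccc(O[Si](C)(C)C(C)(C)C)cc2)[C@]1(C)CCC1=CC(=O)OC1 | intermediate
33 | CNP0301014.1 | C[C@H]1C[C@H](O)C2=C(CCC(=O)[C@]2(C)COC(=O)CCc2ccc(O)cc2)[C@]1(C)CCC1=CC(=O)OC1 | target

**Step count and risks**

Total step count: 20. Longest linear sequence: 19 steps (steps 1–15 and 17–20, from (S)-carvone).

Steps most likely to fail:

1. **Step 9.**
   - Risk: bond formation at the hindered C5 terminus may be so slow that the allenoate dimerises first. The ester may also slip under the diene (loss of exo selectivity), which would invert C4.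
   - Fallback: the pairing of diene face and ester orientation is reversed instead of being forced. It sets out from 11, whose 6S alcohol is silylated (TBSCl, imidazole, DMF) to the 6S silyl ether diene F1. In F1 the silyloxy group lies on the face of C11, so the dienophile has to come from the face of C20.
   - The cycloaddition with 15 is run with EtAlCl2 (more than two equivalents, because the C12 ester binds one) in CH2Cl2 at −78 to −20 °C. The complexed ester then seeks the endo position and the reaction is strongly accelerated. The endo cycloadduct F2 has the same C4 configuration as 16 and differs only at C5 and C6.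
   - HF·pyridine gives the alcohol F3, Dess–Martin oxidation gives the β,γ-unsaturated ketone F4, and catalytic DBU converts it into 19, where the route is rejoined.

2. **Step 12.**
   - Risk: the crowded tetrasubstituted enone may bind poorly to the oxazaborolidine, so that reduction is slow and the facial selectivity at C6 erodes.
   - Fallback: substrate control followed by inversion. It sets out from 19. Luche reduction (NaBH4, CeCl3·7H2O, MeOH) is expected to deliver hydride anti to C17 and give mainly the 6R allylic alcohol F5.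
   - A Mitsunobu reaction with 4-nitrobenzoic acid (PPh3, DIAD, THF) inverts C6 to the 6S 4-nitrobenzoate F6. K2CO3 in MeOH removes the activated benzoate to give 20, where the route is rejoined.

3. **Step 19.**
   - Risk: zinc insertion may be sluggish, and the alkylzinc may be lost by protonation or by β-hydride elimination after transmetalation.
   - Fallback: no organometallic is pre-formed. It sets out from 29, which is joined directly with 30 by nickel-catalysed reductive cross-electrophile coupling (NiCl2(dme), 4,4'-di-tert-butyl-2,2'-bipyridine, Zn powder, DMA, rt). The alkyl radical from the iodide is captured by the alkenylnickel species from the bromide.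
   - This gives 32 directly, where the route is rejoined.

Further compounds
F1 | step 9 | methyl 2-[(1R,4S,6S)-4-[(tert-butyldimethylsilyl)oxy]-2-ethenyl-1,6-dimethylcyclohex-2-en-1-yl]acetate | C[C@H]1C[C@H](O[Si](C)(C)C(C)(C)C)C=C(C=C)[C@]1(C)CC(=O)OC
F2 | step 9 | ethyl (1R,5R,6S,8S,8aR)-8-[(tert-butyldimethylsilyl)oxy]-5-(2-methoxy-2-oxoethyl)-1,5,6-trimethyl-2-methylidene-1,2,3,5,6,7,8,8a-octahydronaphthalene-1-carboxylate | C[C@H]1C[C@H](O[Si](C)(C)C(C)(C)C)[C@@H]2C(=CCC(=C)[C@]2(C)C(=O)OCC)[C@]1(C)CC(=O)OC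
F3 | step 9 | ethyl (1R,5R,6S,8S,8aR)-8-hydroxy-5-(2-methoxy-2-oxoethyl)-1,5,6-trimethyl-2-methylidene-1,2,3,5,6,7,8,8a-octahydronaphthalene-1-carboxylate | C[C@H]1C[C@H](O)[C@@H]2C(=CCC(=C)[C@]2(C)C(=O)OCC)[C@]1(C)CC(=O)OC
F4 | step 9 | ethyl (1R,5R,6S,8aR)-5-(2-methoxy-2-oxoethyl)-1,5,6-trimethyl-2-methylidene-8-oxo-1,2,3,5,6,7,8,8a-octahydronaphthalene-1-carboxylate | C[C@H]1CC(=O)[C@@H]2C(=CCC(=C)[C@]2(C)C(=O)OCC)[C@]1(C)CC(=O)OC
F5 | step 12 | ethyl (1S,5R,6S,8R)-8-hydroxy-5-(2-methoxy-2-oxoethyl)-1,5,6-trimethyl-2-methylidene-1,2,3,4,5,6,7,8-octahydronaphthalene-1-carboxylate | C[C@H]1C[C@@H](O)C2=C(CCC(=C)[C@]2(C)C(=O)OCC)[C@]1(C)CC(=O)OC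
F6 | step 12 | ethyl (1S,5R,6S,8S)-5-(2-methoxy-2-oxoethyl)-1,5,6-trimethyl-2-methylidene-8-[(4-nitrobenzoyl)oxy]-1,2,3,4,5,6,7,8-octahydronaphthalene-1-carboxylate | C[C@H]1C[C@H](OC(=O)c2ccc(cc2)[N+](=O)[O-])C2=C(CCC(=C)[C@]2(C)C(=O)OCC)[C@]1(C)CC(=O)OC
F0 | step 19 | none | none
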